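The earlier runs and the new flask were computed from invented constants, and the scatter is random.

Start from the midnight run: by 2.50 h free monomer read 82.8% of its charge, yet monomer in chains read 0%, with a scatter of 1 percentage point.

- midnight: free monomer 0.49 M; transfer agent 7.4 mM; pre-initiator 1.1 mM; run made earlier
- flask: free monomer 0.49 M; transfer agent 4.90 mM; pre-initiator 1.1 mM; time 8.0 h

midnight run (percent of the free monomer charged)

| time / h | monomer in chains / % | free monomer / % |
|---|---|---|
| 0.200 | 0 | 97.3 |
| 0.667 | 0 | 94.5 |
| 1.00 | 0.9 | 93.9 |
| 1.50 | 1.8 | 89.0 |
| 2.50 | 0 | 82.8 |

(readings scatter by 1 percentage point)

- the average divides the monomer in chains by the number of chains begun, living and dead together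
- the earlier runs do not show the number of chains; that part of a forecast is a guess
- no earlier run changes the charge of transfer agent; that part of a forecast is a guess

* whether the average number of monomer units in a chain (chains begun, living or dead) reaches 50 by 8.0 h (no / yes)
* average number of monomer units in a chain (chains begun, living or dead) at 8.0 h

Count turnovers as at the bench, one chain per transfer agent. For the new flask, take the charge ratio, free monomer charged per transfer agent charged, 100 (the target degree of polymerisation). The length is then this ratio times the fraction of the monomer charge in chains, divided by the fraction of the transfer agent charge that equals the chains begun. Read the midnight fall as first-order, 0.0755 h⁻¹, and assume it holds in the new flask, so reckon 45.3% of the free monomer gone by 8.0 h. If all of that stood in chains, with one chain per transfer agent, the new flask would give 45.3, below 50.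

The rule stops at the midnight readings. At 1.50 h, monomer in chains over monomer gone reads 0.164, but monomer in chains there reads 1.8% against a scatter of 1 point, and at 2.50 h it reads 0%. Assume that ratio holds to 8.0 h, and it brings the new flask down to 7.42. My reckoning therefore gives 7.42 at one chain per transfer agent, and on that same reading the length reaches 50 if chains begun stay below 14.8% of the transfer agent charge, a fraction the midnight run does not show.

The forecast answers no, with length 12: “Even if all the consumed monomer were in chains, the DP would be only about 40, so reaching 50 is unlikely.”

The flask answers yes, passing 50 at 5.81 h and standing at 62.3 at 8.0 h.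

    free monomer + living end → monomer in chains + living end, rate k1*[living end]*[free monomer] (k = 63.0 M⁻¹ h⁻¹)
    free monomer → uncatalysed product (k = 0.0810 h⁻¹)
    free monomer + initiator → living end + monomer in chains (k = 0.640 M⁻¹ h⁻¹)
    living end + transfer agent → dead chain (kL = 9.70 M⁻¹ h⁻¹)
    living end + monomer in chains → dead end (k = 0.110 M⁻¹ h⁻¹)
    pre-initiator ⇌ initiator (K = 0.750, k = 0.0520 h⁻¹)

At 8.00 h the flask holds 2.23% of its monomer charge in chains, dead end stands at 0%, and living end plus dead chain come to 3.57% of the transfer agent charge, so the charge ratio gives 62.5. The half-life of a living end against transfer agent at that time is 15 h, longer than the 8.0 h the flask has run, and 99.5% of the transfer agent remains.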